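**Retrosynthetic overview**

1. The target is three (2S,3R)-ent-fisetinidol units on (+)-catechin: U (C4 bonded to C6 of M), M (C4 bonded to C8 of L), S (C4 bonded to C6 of L) and L (catechin). Every C4–aryl bond is cis to O3, so each is cut to an aryllithium plus a flavan-4-one, with hydride put on C4 last. U, M and S then all come from one ketone, 17.
2. Key disconnection (ketone 14, which becomes M and also U and S): the pyranone ring is cut at O1–C8a and C4–C4a. Enabling feature: in the benzo ring of M, O1 and C4 sit on the neighbouring carbons C8a and C4a, the two ends of an aryne, and O1 and C4 are 1,3-related on the C2–C3 chain (a β-hydroxy amide).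
3. C5 is H in the target and C8a is meta to the C7 oxygen, so a chlorine at C5 can steer the aryne addition and leave at the end; a bromine at C6 later joins U to M, and an iodine put on C6 of L joins S.
4. Order of ring formation: pyranone ring by aryne annulation (step 8), then the C3 oxygen (Rubottom), then the M–L bond (steps 13, 14), the U–M bond (steps 15, 16) and the S–L bond (steps 17 to 19), then global hydrogenolysis (step 20). The catechin rings are bought.

Key step: step 8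

Remark (assumption): 1, 8, 9 and 18 (5,7,3',4'-tetra-O-benzyl-(+)-catechin) are taken as commercial; flavan numbering is used within each unit.

**Route**

Step 1
Reactants: 1 2-bromo-3-chlorophenol
Product: 3 2-bromo-3-chloro-5-(4,4,5,5-tetramethyl-1,3,2-dioxaborolan-2-yl)phenol, via O-borylated aryl boronate 2 (not isolated)
Conditions: [Ir(OMe)(cod)]2 (1.5 mol %), 4,4'-di-tert-butyl-2,2'-bipyridine (3 mol %), HBpin (2.5 equiv), THF, 60 °C; then MeOH/H2O
Reagents that add atoms: pinacolborane, [H]B1OC(C)(C)C(C)(C)O1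
Why: Iridium-catalysed C–H borylation is sterically controlled, and after in-situ O-borylation only C5–H has no ortho substituent, so boron should enter meta to both oxygen and chlorine.

Step 2
Reactants: 3 2-bromo-3-chloro-5-(4,4,5,5-tetramethyl-1,3,2-dioxaborolan-2-yl)phenol
Product: 4 2-[3-(benzyloxy)-4-bromo-5-chlorophenyl]-4,4,5,5-tetramethyl-1,3,2-dioxaborolane
Conditions: BnBr, K2CO3, DMF, rt
Reagents that add atoms: benzyl bromide, BrCc1ccccc1
Why: Williamson etherification of the phenol, which the pinacol boronate should tolerate; benzylating only now keeps the benzyl ring out of the borylation.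

Step 3
Reactants: 4 2-[3-(benzyloxy)-4-bromo-5-chlorophenyl]-4,4,5,5-tetramethyl-1,3,2-dioxaborolane
Product: 5 3-(benzyloxy)-4-bromo-5-chlorophenol
Conditions: KHSO5 (Oxone), acetone/H2O, 0 °C to rt
Reagents that add atoms: potassium peroxymonosulfate, [K+].[O-]S(=O)(=O)OO
Why: Oxidation of the aryl boronate to the phenol, which should leave bromide, chloride and benzyl ether untouched.

Step 4
Reactants: 5 3-(benzyloxy)-4-bromo-5-chlorophenol
Product: 6 3-(benzyloxy)-4-bromo-5-chlorophenyl trifluoromethanesulfonate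
Conditions: Tf2O, pyridine, CH2Cl2, 0 °C
Reagents that add atoms: trifluoromethanesulfonic anhydride, O=S(=O)(OS(=O)(=O)C(F)(F)F)C(F)(F)F
Why: O-sulfonylation of the phenol gives the later leaving group of the aryne precursor and, by deactivating this oxygen, hands regiocontrol in step 5 to the benzyloxy group.

Step 5
Reactants: 6 3-(benzyloxy)-4-bromo-5-chlorophenyl trifluoromethanesulfonate
Product: 7 5-(benzyloxy)-4-bromo-3-chloro-2-iodophenyl trifluoromethanesulfonate
Conditions: NIS, CF3CO2H, MeCN, rt to 40 °C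
Reagents that add atoms: N-iodosuccinimide, O=C1CCC(=O)N1I
Why: Electrophilic aromatic iodination should go para to the only activating group (OBn), that is to the carbon between OTf and Cl; the other free position is ortho to OBn and flanked by OBn and OTf.

Step 6
Reactants: 8 methyl 3,4-bis(benzyloxy)benzoate; 9 N-methoxy-N-methylacetamide
Product: 10 3-[3,4-bis(benzyloxy)phenyl]-N-methoxy-N-methyl-3-oxopropanamide
Conditions: 9, LDA (2.2 equiv), THF, −78 °C; then 8, −78 to 0 °C; aq NH4Cl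
Reagents that add atoms: none
Why: Crossed Claisen condensation of the amide lithium enolate with the non-enolisable ester, the second equivalent of base holding the product as its enolate.

Step 7
Reactants: 10 3-[3,4-bis(benzyloxy)phenyl]-N-methoxy-N-methyl-3-oxopropanamide
Product: 11 (3R)-3-[3,4-bis(benzyloxy)phenyl]-3-hydroxy-N-methoxy-N-methylpropanamide
Conditions: RuCl[(R,R)-TsDPEN](p-cymene) (1 mol %), HCO2H/Et3N (5:2), DMF, 40 °C
Reagents that add atoms: none
Why: Noyori asymmetric transfer hydrogenation of the aryl ketone, in which the (R,R)-catalyst should give the (R)-benzylic alcohol by the same aryl/alkyl discrimination as for acetophenone.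

Step 8
Reactants: 11 (3R)-3-[3,4-bis(benzyloxy)phenyl]-3-hydroxy-N-methoxy-N-methylpropanamide; 7 5-(benzyloxy)-4-bromo-3-chloro-2-iodophenyl trifluoromethanesulfonate
Product: 14 (2R)-7-(benzyloxy)-2-[3,4-bis(benzyloxy)phenyl]-6-bromo-5-chloro-2,3-dihydro-4H-chromen-4-one, via aryne 12 (not isolated), via chloromagnesium hemiaminal 13 (not isolated)
Conditions: 11, NaH (1.05 equiv), THF, 0 °C; add 7, −78 °C; Me3SiCH2MgCl (1.1 equiv), −78 to 0 °C; aq NH4Cl
Reagents that add atoms: none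
Why: Proposed new method: iodine–magnesium exchange at the iodide of 7 (flanked by OTf and Cl, so much faster than at the bromide) and loss of MgCl(OTf) should release aryne 12; the sodium alkoxide of 11 adds to it, and the aryl carbanion so formed, held as the arylmagnesium, attacks the Weinreb carbonyl to give chelate 13, which gives up ketone 14 only on quench. The closest known reaction types are the aryne annulation of salicylate esters to xanthones (O-arylation, then acyl substitution by the aryl anion), the addition of magnesium amides and thiolates to arynes with trapping of the new arylmagnesium, and Parham-type cyclisation onto Weinreb amides; an aliphatic β-hydroxy amide alkoxide has not been used in this way. The pyranone ring is closed in a formal [4+2] sense: intermolecular C8a–O bond formation, then 6-exo-trig acyl substitution at C4 by C4a. No stereocentre is formed, and C2 should keep its configuration because neither bond is made at it and no free ketone (which could open to the chalcone) exists while base is present. The step needs oxygen to attack the aryne carbon remote from chlorine; the C5 chlorine secures this (inductive stabilisation of the C4a carbanion, aryne distortion), helped by the C6 bromine meta to C4a and outweighing the C7 benzyloxy group. It also needs ring closure to outrun protonation of the aryl carbanion, which the aprotic medium (alkoxide preformed, no free OH) and the six-membered transition state should provide.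

Step 9
Reactants: 14 (2R)-7-(benzyloxy)-2-[3,4-bis(benzyloxy)phenyl]-6-bromo-5-chloro-2,3-dihydro-4H-chromen-4-one
Product: 16 (2S,3S)-7-(benzyloxy)-2-[3,4-bis(benzyloxy)phenyl]-6-bromo-5-chloro-3-hydroxy-2,3-dihydro-4H-chromen-4-one, via silyl enol ether 15 (not isolated)
Conditions: TMSOTf, Et3N, CH2Cl2, 0 °C; then DMDO (acetone), CH2Cl2, −40 to 0 °C; then aq citric acid, THF
Reagents that add atoms: dimethyldioxirane, CC1(C)OO1
Why: Rubottom oxidation, in which the silyl enol ether should be epoxidised anti to the C2 aryl group so that the 3-hydroxyl ends up trans to it (2S,3S); soft enolisation avoids the metal enolate that could open the pyranone ring.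

Step 10
Reactants: 16 (2S,3S)-7-(benzyloxy)-2-[3,4-bis(benzyloxy)phenyl]-6-bromo-5-chloro-3-hydroxy-2,3-dihydro-4H-chromen-4-one
Product: 17 (2S,3S)-3,7-bis(benzyloxy)-2-[3,4-bis(benzyloxy)phenyl]-6-bromo-5-chloro-2,3-dihydro-4H-chromen-4-one
Conditions: BnBr, Ag2O, CH2Cl2, rt, dark
Reagents that add atoms: benzyl bromide, BrCc1ccccc1
Why: Silver-oxide-mediated O-benzylation works without a strong base, so the 2,3-trans ketone should be neither epimerised nor ring-opened.

Step 11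
Reactants: 18 (2R,3S)-5,7-bis(benzyloxy)-2-[3,4-bis(benzyloxy)phenyl]chroman-3-ol
Product: 19 (2R,3S)-3,5,7-tris(benzyloxy)-2-[3,4-bis(benzyloxy)phenyl]chromane
Conditions: NaH, BnBr, n-Bu4NI (cat.), DMF, 0 °C to rt
Reagents that add atoms: benzyl bromide, BrCc1ccccc1
Why: Williamson benzylation of the remaining secondary alcohol.

Step 12
Reactants: 19 (2R,3S)-3,5,7-tris(benzyloxy)-2-[3,4-bis(benzyloxy)phenyl]chromane
Product: 20 (2R,3S)-3,5,7-tris(benzyloxy)-2-[3,4-bis(benzyloxy)phenyl]-8-bromochromane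
Conditions: NBS (1.0 equiv), CH2Cl2, −78 °C to rt
Reagents that add atoms: N-bromosuccinimide, O=C1CCC(=O)N1Br
Why: Electrophilic bromination of the phloroglucinol-type benzo ring, C8 being the position that reacts first in catechin benzyl ethers.

Step 13
Reactants: 20 (2R,3S)-3,5,7-tris(benzyloxy)-2-[3,4-bis(benzyloxy)phenyl]-8-bromochromane; 17 (2S,3S)-3,7-bis(benzyloxy)-2-[3,4-bis(benzyloxy)phenyl]-6-bromo-5-chloro-2,3-dihydro-4H-chromen-4-one
Product: 22 M–L carbinol (2S,3S)-3,7-bis(benzyloxy)-2-[3,4-bis(benzyloxy)phenyl]-6-bromo-5-chloro-4-{(2R,3S)-3,5,7-tris(benzyloxy)-2-[3,4-bis(benzyloxy)phenyl]chroman-8-yl}chroman-4-ol (carbinol centre C4 undefined), via 8-lithio catechin ether 21 (not isolated)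
Conditions: t-BuLi (2.1 equiv), THF, −78 °C; then 17, −78 °C; aq NH4Cl
Reagents that add atoms: none
Why: Bromine–lithium exchange and 1,2-addition of the aryllithium to the C4 ketone (organolithium addition, precedented for 3-O-protected flavan-4-ones); the carbinol centre needs no control because step 14 erases it.

Step 14
Reactants: 22 M–L carbinol
Product: 23 M–L dimer (2S,3R,4R)-3,7-bis(benzyloxy)-2-[3,4-bis(benzyloxy)phenyl]-6-bromo-5-chloro-4-{(2R,3S)-3,5,7-tris(benzyloxy)-2-[3,4-bis(benzyloxy)phenyl]chroman-8-yl}chromane (4-aryl cis to 3-OBn)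
Conditions: Bu3SnH, CF3CO2H, CH2Cl2, 0 °C
Reagents that add atoms: none
Why: Ionic hydrogenation, in which acid ionises the doubly benzylic tertiary alcohol and Bu3SnH should deliver hydride anti to the neighbouring 3-benzyloxy group (the face that carbon nucleophiles take in 2,3-trans flavan-4-yl cations), placing the C4 aryl group cis to O3.

Step 15
Reactants: 23 M–L dimer; 17 (2S,3S)-3,7-bis(benzyloxy)-2-[3,4-bis(benzyloxy)phenyl]-6-bromo-5-chloro-2,3-dihydro-4H-chromen-4-one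
Product: 25 U–M–L trimer carbinol (carbinol centre of unit U undefined), via 6-lithio dimer 24 (not isolated)
Conditions: t-BuLi (2.1 equiv), THF/Et2O, −100 °C; then 17, −100 to −78 °C; aq NH4Cl
Reagents that add atoms: none
Why: Bromine–lithium exchange at C6 of unit M (the only aryl bromide present) and 1,2-addition of the aryllithium to ketone 17 (organolithium addition as in step 13); the low temperature should keep the ortho-chloro aryllithium from losing LiCl, and the carbinol centre is erased in step 16.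

Step 16
Reactants: 25 U–M–L trimer carbinol
Product: 26 U–M–L trimer (C4–aryl bond of unit U cis to its 3-benzyloxy group)
Conditions: Bu3SnH, CF3CO2H, CH2Cl2, 0 °C
Reagents that add atoms: none
Why: Ionic hydrogenation as in step 14, in which the flavan-4-yl cation of unit U should take hydride anti to its 3-benzyloxy group and so set the new C4 centre 3,4-cis.

Step 17
Reactants: 26 U–M–L trimer
Product: 27 iodo trimer (iodine at C6 of unit L)
Conditions: NIS (1.05 equiv), CH2Cl2, −20 °C to rt, dark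
Reagents that add atoms: N-iodosuccinimide, O=C1CCC(=O)N1I
Why: Electrophilic aromatic iodination at C6 of unit L, the only free position on the only benzo ring that carries three oxygen substituents; the halogenated benzo rings and the catechol ether rings are far less nucleophilic.

Step 18
Reactants: 27 iodo trimer; 17 (2S,3S)-3,7-bis(benzyloxy)-2-[3,4-bis(benzyloxy)phenyl]-6-bromo-5-chloro-2,3-dihydro-4H-chromen-4-one
Product: 29 tetramer carbinol (carbinol centre of unit S undefined), via 6-lithio trimer 28 (not isolated)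
Conditions: n-BuLi (1.0 equiv), THF/Et2O, −100 °C; then 17, −100 to −78 °C; aq NH4Cl
Reagents that add atoms: none
Why: Iodine–lithium exchange, which is much faster than bromine–lithium exchange and with one equivalent of n-BuLi at −100 °C should spare the aryl bromide of unit U, followed by 1,2-addition of the aryllithium to ketone 17 (organolithium addition as in step 13); the carbinol centre is erased in step 19.

Step 19
Reactants: 29 tetramer carbinol
Product: 30 protected tetramer (heptadeca-O-benzyl ether; three aryl chlorides; two aryl bromides; all C4–aryl bonds cis to O3)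
Conditions: Bu3SnH, CF3CO2H, CH2Cl2, 0 °C
Reagents that add atoms: none
Why: Ionic hydrogenation as in step 14, the cation of unit S taking hydride anti to its 3-benzyloxy group, which should set the last C4 centre 3,4-cis.

Step 20
Reactants: 30 protected tetramer
Product: 31 ent-fisetinidol-(4α→6)-ent-fisetinidol-(4α→8)-catechin-(6→4α)-ent-fisetinidol (CNP0126838.1)
Conditions: H2 (1 atm), Pd(OH)2/C, NaOAc, THF/MeOH/H2O, rt
Reagents that add atoms: none
Why: Hydrogenolysis of the seventeen benzyl ethers with concurrent hydrodehalogenation of three aryl chlorides and two aryl bromides (acetate takes up HX); no stereocentre is involved and the 5-deoxy interflavanyl bonds should tolerate the conditions.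

**Compound list**

1 | 2-bromo-3-chlorophenol | Oc1cccc(Cl)c1Br | starting material
2 | 2-[2-bromo-3-chloro-5-(4,4,5,5-tetramethyl-1,3,2-dioxaborolan-2-yl)phenoxy]-4,4,5,5-tetramethyl-1,3,2-dioxaborolane | CC1(C)OB(Oc2cc(B3OC(C)(C)C(C)(C)O3)cc(Cl)c2Br)OC1(C)C | intermediate
3 | 2-bromo-3-chloro-5-(4,4,5,5-tetramethyl-1,3,2-dioxaborolan-2-yl)phenol | Oc1cc(B2OC(C)(C)C(C)(C)O2)cc(Cl)c1Br | intermediate
4 | 2-[3-(benzyloxy)-4-bromo-5-chlorophenyl]-4,4,5,5-tetramethyl-1,3,2-dioxaborolane | Clc1cc(B2OC(C)(C)C(C)(C)O2)cc(OCc2ccccc2)c1Br | intermediate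
5 | 3-(benzyloxy)-4-bromo-5-chlorophenol | Oc1cc(Cl)c(Br)c(OCc2ccccc2)c1 | intermediate
6 | 3-(benzyloxy)-4-bromo-5-chlorophenyl trifluoromethanesulfonate | FC(F)(F)S(=O)(=O)Oc1cc(Cl)c(Br)c(OCc2ccccc2)c1 | intermediate
7 | 5-(benzyloxy)-4-bromo-3-chloro-2-iodophenyl trifluoromethanesulfonate | FC(F)(F)S(=O)(=O)Oc1cc(OCc2ccccc2)c(Br)c(Cl)c1I | intermediate
8 | methyl 3,4-bis(benzyloxy)benzoate | COC(=O)c1ccc(OCc2ccccc2)c(OCc2ccccc2)c1 | starting material
9 | N-methoxy-N-methylacetamide | CC(=O)N(C)OC | starting material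
10 | 3-[3,4-bis(benzyloxy)phenyl]-N-methoxy-N-methyl-3-oxopropanamide | CON(C)C(=O)CC(=O)c1ccc(OCc2ccccc2)c(OCc2ccccc2)c1 | intermediate
11 | (3R)-3-[3,4-bis(benzyloxy)phenyl]-3-hydroxy-N-methoxy-N-methylpropanamide | O[C@@H](c1ccc(OCc2ccccc2)c(OCc2ccccc2)c1)CC(=O)N(C)OC | intermediate
12 | 5-(benzyloxy)-4-bromo-3-chlorobenzyne (1,2-didehydrobenzene) | ClC1=C(Br)C(OCc2ccccc2)=CC#C1 | intermediate
13 | chloromagnesium alkoxide of (2R)-7-(benzyloxy)-2-[3,4-bis(benzyloxy)phenyl]-6-bromo-5-chloro-4-[methoxy(methyl)amino]chroman-4-ol (C4 undefined) | Brc1c(Cl)c2c(cc1OCc1ccccc1)O[C@@H](c1ccc(OCc3ccccc3)c(OCc3ccccc3)c1)CC2(O[Mg]Cl)N(C)OC | intermediate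
14 | (2R)-7-(benzyloxy)-2-[3,4-bis(benzyloxy)phenyl]-6-bromo-5-chloro-2,3-dihydro-4H-chromen-4-one | Brc1c(Cl)c2c(cc1OCc1ccccc1)O[C@@H](c1ccc(OCc3ccccc3)c(OCc3ccccc3)c1)CC2=O | intermediate
15 | (2R)-7-(benzyloxy)-2-[3,4-bis(benzyloxy)phenyl]-6-bromo-5-chloro-4-(trimethylsilyloxy)-2H-chromene | Brc1c(Cl)c2c(cc1OCc1ccccc1)O[C@@H](c1ccc(OCc3ccccc3)c(OCc3ccccc3)c1)C=C2O[Si](C)(C)C | intermediate
16 | (2S,3S)-7-(benzyloxy)-2-[3,4-bis(benzyloxy)phenyl]-6-bromo-5-chloro-3-hydroxy-2,3-dihydro-4H-chromen-4-one | Brc1c(Cl)c2c(cc1OCc1ccccc1)O[C@@H](c1ccc(OCc3ccccc3)c(OCc3ccccc3)c1)[C@H](O)C2=O | intermediate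
17 | (2S,3S)-3,7-bis(benzyloxy)-2-[3,4-bis(benzyloxy)phenyl]-6-bromo-5-chloro-2,3-dihydro-4H-chromen-4-one | Brc1c(Cl)c2c(cc1OCc1ccccc1)O[C@@H](c1ccc(OCc3ccccc3)c(OCc3ccccc3)c1)[C@H](OCc1ccccc1)C2=O | intermediate
18 | (2R,3S)-5,7-bis(benzyloxy)-2-[3,4-bis(benzyloxy)phenyl]chroman-3-ol (5,7,3',4'-tetra-O-benzyl-(+)-catechin) | c1ccccc1COc1cc(OCc2ccccc2)c2c(c1)O[C@H](c1ccc(OCc3ccccc3)c(OCc3ccccc3)c1)[C@@H](O)C2 | starting material
19 | (2R,3S)-3,5,7-tris(benzyloxy)-2-[3,4-bis(benzyloxy)phenyl]chromane | c1ccccc1COc1cc(OCc2ccccc2)c2c(c1)O[C@H](c1ccc(OCc3ccccc3)c(OCc3ccccc3)c1)[C@@H](OCc1ccccc1)C2 | intermediate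
20 | (2R,3S)-3,5,7-tris(benzyloxy)-2-[3,4-bis(benzyloxy)phenyl]-8-bromochromane | c1ccccc1COc1cc(OCc2ccccc2)c2c(c1Br)O[C@H](c1ccc(OCc3ccccc3)c(OCc3ccccc3)c1)[C@@H](OCc1ccccc1)C2 | intermediate
21 | (2R,3S)-3,5,7-tris(benzyloxy)-2-[3,4-bis(benzyloxy)phenyl]chroman-8-yllithium | c1ccccc1COc1cc(OCc2ccccc2)c2c(c1[Li])O[C@H](c1ccc(OCc3ccccc3)c(OCc3ccccc3)c1)[C@@H](OCc1ccccc1)C2 | intermediate
22 | M–L carbinol: ketone 17 carrying at C4 a hydroxyl and C8 of 19 (carbinol centre undefined) | Brc1c(Cl)c2c(cc1OCc1ccccc1)O[C@@H](c1ccc(OCc3ccccc3)c(OCc3ccccc3)c1)[C@H](OCc1ccccc1)C2(O)c1c(OCc2ccccc2)cc(OCc2ccccc2)c2c1O[C@H](c1ccc(OCc3ccccc3)c(OCc3ccccc3)c1)[C@@H](OCc1ccccc1)C2 | intermediate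
23 | M–L dimer: unit M (2S,3R,4R; 5-Cl, 6-Br; 4-aryl cis to 3-OBn) bonded through C4 to C8 of penta-O-benzylcatechin | Brc1c(Cl)c2c(cc1OCc1ccccc1)O[C@@H](c1ccc(OCc3ccccc3)c(OCc3ccccc3)c1)[C@H](OCc1ccccc1)[C@@H]2c1c(OCc2ccccc2)cc(OCc2ccccc2)c2c1O[C@H](c1ccc(OCc3ccccc3)c(OCc3ccccc3)c1)[C@@H](OCc1ccccc1)C2 | intermediate
24 | 6-lithio dimer: 23 with the bromine at C6 of unit M replaced by lithium | [Li]c1c(Cl)c2c(cc1OCc1ccccc1)O[C@@H](c1ccc(OCc3ccccc3)c(OCc3ccccc3)c1)[C@H](OCc1ccccc1)[C@@H]2c1c(OCc2ccccc2)cc(OCc2ccccc2)c2c1O[C@H](c1ccc(OCc3ccccc3)c(OCc3ccccc3)c1)[C@@H](OCc1ccccc1)C2 | intermediate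
25 | U–M–L trimer carbinol: 23 with the bromine at C6 of unit M replaced by C4 of a 4-hydroxy unit derived from 17 (carbinol centre undefined) | c1ccccc1COc1c(Br)c(Cl)c2c(c1)O[C@@H](c1ccc(OCc3ccccc3)c(OCc3ccccc3)c1)[C@H](OCc1ccccc1)C2(O)c1c(Cl)c2c(cc1OCc1ccccc1)O[C@@H](c1ccc(OCc3ccccc3)c(OCc3ccccc3)c1)[C@H](OCc1ccccc1)[C@@H]2c1c(OCc2ccccc2)cc(OCc2ccccc2)c2c1O[C@H](c1ccc(OCc3ccccc3)c(OCc3ccccc3)c1)[C@@H](OCc1ccccc1)C2 | intermediate
26 | U–M–L trimer: unit U (5-Cl, 6-Br) bonded through C4 to C6 of unit M (5-Cl), unit M bonded through C4 to C8 of penta-O-benzylcatechin; both C4–aryl bonds cis to O3 | c1ccccc1COc1c(Br)c(Cl)c2c(c1)O[C@@H](c1ccc(OCc3ccccc3)c(OCc3ccccc3)c1)[C@H](OCc1ccccc1)[C@@H]2c1c(Cl)c2c(cc1OCc1ccccc1)O[C@@H](c1ccc(OCc3ccccc3)c(OCc3ccccc3)c1)[C@H](OCc1ccccc1)[C@@H]2c1c(OCc2ccccc2)cc(OCc2ccccc2)c2c1O[C@H](c1ccc(OCc3ccccc3)c(OCc3ccccc3)c1)[C@@H](OCc1ccccc1)C2 | intermediate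
27 | iodo trimer: 26 with iodine at C6 of unit L | c1ccccc1COc1c(Br)c(Cl)c2c(c1)O[C@@H](c1ccc(OCc3ccccc3)c(OCc3ccccc3)c1)[C@H](OCc1ccccc1)[C@@H]2c1c(Cl)c2c(cc1OCc1ccccc1)O[C@@H](c1ccc(OCc3ccccc3)c(OCc3ccccc3)c1)[C@H](OCc1ccccc1)[C@@H]2c1c(OCc2ccccc2)c(I)c(OCc2ccccc2)c2c1O[C@H](c1ccc(OCc3ccccc3)c(OCc3ccccc3)c1)[C@@H](OCc1ccccc1)C2 | intermediate
28 | 6-lithio trimer: 27 with the iodine replaced by lithium | c1ccccc1COc1c(Br)c(Cl)c2c(c1)O[C@@H](c1ccc(OCc3ccccc3)c(OCc3ccccc3)c1)[C@H](OCc1ccccc1)[C@@H]2c1c(Cl)c2c(cc1OCc1ccccc1)O[C@@H](c1ccc(OCc3ccccc3)c(OCc3ccccc3)c1)[C@H](OCc1ccccc1)[C@@H]2c1c(OCc2ccccc2)c([Li])c(OCc2ccccc2)c2c1O[C@H](c1ccc(OCc3ccccc3)c(OCc3ccccc3)c1)[C@@H](OCc1ccccc1)C2 | intermediate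
29 | tetramer carbinol: 27 with the iodine replaced by C4 of a 4-hydroxy unit derived from 17 (carbinol centre undefined) | c1ccccc1COc1c(Br)c(Cl)c2c(c1)O[C@@H](c1ccc(OCc3ccccc3)c(OCc3ccccc3)c1)[C@H](OCc1ccccc1)[C@@H]2c1c(Cl)c2c(cc1OCc1ccccc1)O[C@@H](c1ccc(OCc3ccccc3)c(OCc3ccccc3)c1)[C@H](OCc1ccccc1)[C@@H]2c1c(OCc2ccccc2)c(C2(O)c3c(Cl)c(Br)c(OCc4ccccc4)cc3O[C@@H](c3ccc(OCc4ccccc4)c(OCc4ccccc4)c3)[C@@H]2OCc2ccccc2)c(OCc2ccccc2)c2c1O[C@H](c1ccc(OCc3ccccc3)c(OCc3ccccc3)c1)[C@@H](OCc1ccccc1)C2 | intermediate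
30 | protected tetramer: heptadeca-O-benzyl ether with 5-Cl on U, M, S and 6-Br on U, S; all C4–aryl bonds cis to O3 | c1ccccc1COc1c(Br)c(Cl)c2c(c1)O[C@@H](c1ccc(OCc3ccccc3)c(OCc3ccccc3)c1)[C@H](OCc1ccccc1)[C@@H]2c1c(Cl)c2c(cc1OCc1ccccc1)O[C@@H](c1ccc(OCc3ccccc3)c(OCc3ccccc3)c1)[C@H](OCc1ccccc1)[C@@H]2c1c(OCc2ccccc2)c([C@@H]2c3c(Cl)c(Br)c(OCc4ccccc4)cc3O[C@@H](c3ccc(OCc4ccccc4)c(OCc4ccccc4)c3)[C@@H]2OCc2ccccc2)c(OCc2ccccc2)c2c1O[C@H](c1ccc(OCc3ccccc3)c(OCc3ccccc3)c1)[C@@H](OCc1ccccc1)C2 | intermediate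
31 | CNP0126838.1: U (2S,3R,4R), M (2S,3R,4S), S (2S,3R,4S) ent-fisetinidol units on (2R,3S)-catechin | Oc1ccc2c(c1)O[C@@H](c1ccc(O)c(O)c1)[C@H](O)[C@@H]2c1cc2c(cc1O)O[C@@H](c1ccc(O)c(O)c1)[C@H](O)[C@@H]2c1c(O)c([C@@H]2c3ccc(O)cc3O[C@@H](c3ccc(O)c(O)c3)[C@@H]2O)c(O)c2c1O[C@H](c1ccc(O)c(O)c1)[C@@H](O)C2 | target

**Step count and risks**

Total step count: 20. Longest linear sequence: 16 steps (1–5, 8–10, 13–20).

Steps most likely to fail:

Step 8 (proposed new method). The alkoxide may add too slowly to the short-lived aryne, so that the aryne reacts with itself, or the aryl carbanion may be protonated before it closes the ring. Fallback with known reactions, setting out from 7 and 10 and coming back at 14: the triflate of 7 is cleaved with Et4NOH in dioxane to 5-(benzyloxy)-4-bromo-3-chloro-2-iodophenol F1. Ketone 10 is reduced as in step 7 but with RuCl[(S,S)-TsDPEN](p-cymene) to (3S)-3-[3,4-bis(benzyloxy)phenyl]-3-hydroxy-N-methoxy-N-methylpropanamide F2. Mitsunobu etherification (PPh3, DIAD, THF, 0 °C) should join F1 and F2 with inversion to (3R)-3-[5-(benzyloxy)-4-bromo-3-chloro-2-iodophenoxy]-3-[3,4-bis(benzyloxy)phenyl]-N-methoxy-N-methylpropanamide F3. Iodine–magnesium exchange (i-PrMgCl·LiCl, THF, −40 to 0 °C) then closes the ring on the Weinreb amide (Parham-type cyclisation) and should give 14 after quench.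

Step 18. The halogen–lithium exchange may fail to discriminate between the aryl iodide of unit L and the aryl bromide of unit U, or the hindered aryllithium may enolise ketone 17 instead of adding to it. Fallback, setting out from 23 and coming back at 30, in which both carbon–lithium bonds are made before any bromine-bearing ketone is present: 23 is brominated with NBS (CH2Cl2, −40 to 0 °C) at C6 of unit L to give the M–L dibromide F4. Both bromines are exchanged with t-BuLi (4.2 equiv, THF/Et2O, −100 °C), and ketone 17 (2.4 equiv) is then added to give the bis-carbinol F5. Twofold ionic hydrogenation (Bu3SnH, CF3CO2H, CH2Cl2, 0 °C) should then give 30.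

Step 20. Hydrogenolysis may stall with the hindered C5 chlorines still in place, or the debenzylation may be slowed by the halide salts. Fallback, setting out from 30 and coming back at 31, with the two tasks separated: 30 is first hydrodehalogenated homogeneously with [Pd(allyl)Cl(IPr)] (IPr = 1,3-bis(2,6-diisopropylphenyl)imidazol-2-ylidene), NaOt-Bu and i-PrOH in toluene at 60 °C to the halogen-free heptadeca-O-benzyl tetramer F6. F6 is then debenzylated with H2 and Pd(OH)2/C in THF/MeOH to 31.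

**Further compounds**

F1 | step 8 | 5-(benzyloxy)-4-bromo-3-chloro-2-iodophenol | Oc1cc(OCc2ccccc2)c(Br)c(Cl)c1I
F2 | step 8 | (3S)-3-[3,4-bis(benzyloxy)phenyl]-3-hydroxy-N-methoxy-N-methylpropanamide | O[C@H](c1ccc(OCc2ccccc2)c(OCc2ccccc2)c1)CC(=O)N(C)OC
F3 | step 8 | (3R)-3-[5-(benzyloxy)-4-bromo-3-chloro-2-iodophenoxy]-3-[3,4-bis(benzyloxy)phenyl]-N-methoxy-N-methylpropanamide | Ic1c(Cl)c(Br)c(OCc2ccccc2)cc1O[C@@H](c1ccc(OCc2ccccc2)c(OCc2ccccc2)c1)CC(=O)N(C)OC
F4 | step 18 | M–L dibromide: 23 with bromine also at C6 of unit L | Brc1c(Cl)c2c(cc1OCc1ccccc1)O[C@@H](c1ccc(OCc3ccccc3)c(OCc3ccccc3)c1)[C@H](OCc1ccccc1)[C@@H]2c1c(OCc2ccccc2)c(Br)c(OCc2ccccc2)c2c1O[C@H](c1ccc(OCc3ccccc3)c(OCc3ccccc3)c1)[C@@H](OCc1ccccc1)C2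
F5 | step 18 | bis-carbinol: F4 with both bromines replaced by C4 of a 4-hydroxy unit derived from 17 (two carbinol centres undefined) | c1ccccc1COc1c(Br)c(Cl)c2c(c1)O[C@@H](c1ccc(OCc3ccccc3)c(OCc3ccccc3)c1)[C@H](OCc1ccccc1)C2(O)c1c(Cl)c2c(cc1OCc1ccccc1)O[C@@H](c1ccc(OCc3ccccc3)c(OCc3ccccc3)c1)[C@H](OCc1ccccc1)[C@@H]2c1c(OCc2ccccc2)c(C2(O)c3c(Cl)c(Br)c(OCc4ccccc4)cc3O[C@@H](c3ccc(OCc4ccccc4)c(OCc4ccccc4)c3)[C@@H]2OCc2ccccc2)c(OCc2ccccc2)c2c1O[C@H](c1ccc(OCc3ccccc3)c(OCc3ccccc3)c1)[C@@H](OCc1ccccc1)C2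
F6 | step 20 | halogen-free heptadeca-O-benzyl tetramer (30 without chlorine and bromine) | c1ccccc1COc1ccc2c(c1)O[C@@H](c1ccc(OCc3ccccc3)c(OCc3ccccc3)c1)[C@H](OCc1ccccc1)[C@@H]2c1cc2c(cc1OCc1ccccc1)O[C@@H](c1ccc(OCc3ccccc3)c(OCc3ccccc3)c1)[C@H](OCc1ccccc1)[C@@H]2c1c(OCc2ccccc2)c([C@@H]2c3ccc(OCc4ccccc4)cc3O[C@@H](c3ccc(OCc4ccccc4)c(OCc4ccccc4)c3)[C@@H]2OCc2ccccc2)c(OCc2ccccc2)c2c1O[C@H](c1ccc(OCc3ccccc3)c(OCc3ccccc3)c1)[C@@H](OCc1ccccc1)C2
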